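**Retrosynthetic overview**
1. The α-methylene ε-lactone (O12–C17) is closed last, from an acrylic acid made by oxidising the isopropenyl methyl group; both acetates come from one late diacetylation.
2. The 14-membered carbocycle comes from C2–C3 bond formation: light-driven decarboxylative chromium addition of a C2 radical (CO2 lost) to a C3 aldehyde, which also sets C3.
3. The open-chain hydroxy acid comes from a Baeyer–Villiger lactone of a carvone-derived cyclohexanone (C12–O with retention). The cis-oxolane (C4–O–C7) comes from osmium oxidative cyclisation of a 7,8-diol, itself from an O11-directed epoxidation of the (E)-C7=C8 alkene and inverting hydrolysis.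
4. C11–C12 comes from a reductive aldol of (S)-carvone with (4E)-4,8-dimethylnona-4,8-dienal (Claisen product of methacrolein and a homomethallyl Grignard reagent).
5. Ring order: cyclohexanone (bought) → oxolane → temporary ε-lactone → 14-membered ring → α-methylene ε-lactone.

Atom labels used below (cembrane type): ring carbons C1–C14; C1 carries C15(=C16H2)–C17; methyls C18 on C4, C19 on C8, C20 on C12. The target is 1S,3R,4S,7R,8S,11S,12S.

**Step 1**
Reactants: 1 4-bromo-2-methylbut-1-ene; 2 methacrolein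
Product: 4 rac-2,6-dimethylhepta-1,6-dien-3-ol, via Grignard reagent 3 (not isolated)
Conditions: Mg, THF, rt; then 2, −78 → 0 °C; aq. NH4Cl
Reagents that add atoms: none
Why: Grignard formation from the homoallylic bromide and 1,2-addition to the enal give the isopropenyl carbinol, whose racemic carbinol centre is erased in the next step.

**Step 2**
Reactants: 4 rac-2,6-dimethylhepta-1,6-dien-3-ol; 5 ethyl vinyl ether
Product: 7 (4E)-4,8-dimethylnona-4,8-dienal, via allyl vinyl ether 6 (not isolated)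
Conditions: 5 (excess), Hg(OAc)2 (5 mol%), reflux; evaporate; PhMe, 140 °C, sealed tube
Reagents that add atoms: none
Why: Vinyl ether exchange followed by an aliphatic Claisen rearrangement through a chair transition state with the chain equatorial gives the (E)-trisubstituted C7=C8 alkene (expected ≥95:5) and removes the racemic carbinol.

**Step 3**
Reactants: 8 (S)-(+)-carvone; 7 (4E)-4,8-dimethylnona-4,8-dienal
Product: 10 (2S,5S)-2-[(1S,4E)-1-hydroxy-4,8-dimethylnona-4,8-dien-1-yl]-2-methyl-5-(prop-1-en-2-yl)cyclohexan-1-one, via lithium enolate 9 (not isolated)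
Conditions: LiBH(s-Bu)3 (L-Selectride, 1.0 equiv), THF, −78 °C; then 7, −78 °C; aq. NH4Cl
Reagents that add atoms: none
Why: Conjugate hydride reduction gives the tetrasubstituted enolate regiospecifically, and the reductive aldol then sets C12 by stereoelectronically preferred axial C–C bond formation cis to the equatorial isopropenyl group and C11 through a Zimmerman–Traxler chair with the aldehyde chain equatorial, so both new centres are controlled by the carvone centre (moderate dr expected, minor isomers removed by chromatography).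

**Step 4**
Reactants: 10 (2S,5S)-2-[(1S,4E)-1-hydroxy-4,8-dimethylnona-4,8-dien-1-yl]-2-methyl-5-(prop-1-en-2-yl)cyclohexan-1-one
Product: 12 (1S)-1-[(1S,4S)-1-methyl-2-oxo-4-(prop-1-en-2-yl)cyclohexyl]-3-[(2R,3R)-2-methyl-3-(3-methylbut-3-en-1-yl)oxiran-2-yl]propyl acetate, via epoxy alcohol 11 (not isolated)
Conditions: VO(acac)2 (5 mol%), t-BuOOH, NaOAc, PhMe, 0 °C → rt; then Ac2O, Et3N, DMAP, 0 °C
Reagents that add atoms: tert-butyl hydroperoxide CC(C)(C)OO; acetic anhydride CC(=O)OC(C)=O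
Why: Hydroxyl-directed vanadium-catalysed epoxidation of the bishomoallylic alcohol delivers oxygen through a chair-like vanadate transition state (bulky C12 substituent equatorial, C8 methyl turned away from C10) to give the (7R,8R)-epoxide, and in-pot acetylation caps O11 before it can open the epoxide.

**Step 5**
Reactants: 12 (1S)-1-[(1S,4S)-1-methyl-2-oxo-4-(prop-1-en-2-yl)cyclohexyl]-3-[(2R,3R)-2-methyl-3-(3-methylbut-3-en-1-yl)oxiran-2-yl]propyl acetate
Product: 14 (1S,4S)-4-hydroxy-4-[(2R,5S)-5-(hydroxymethyl)-5-methyloxolan-2-yl]-1-[(1S,4S)-1-methyl-2-oxo-4-(prop-1-en-2-yl)cyclohexyl]pentyl acetate, via diol 13 (not isolated)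
Conditions: HClO4 (5 mol%), THF/H2O, 0 °C; then K2OsO2(OH)4 (5 mol%), pyridine N-oxide, citric acid, Cu(OTf)2, MeCN/H2O (pH 6.5), 60 °C
Reagents that add atoms: water O; pyridine N-oxide [O-][n+]1ccccc1
Why: Acid hydrolysis opens the epoxide at tertiary C8 with inversion to the (7R,8S)-diol, whose osmate ester undergoes osmium-catalysed oxidative cyclisation (syn addition of O7 and an oxo ligand to the 1,1-disubstituted alkene) through a chelated transition state that gives only the 2,5-cis oxolane, fixing C4 as S.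

**Step 6**
Reactants: 14 (1S,4S)-4-hydroxy-4-[(2R,5S)-5-(hydroxymethyl)-5-methyloxolan-2-yl]-1-[(1S,4S)-1-methyl-2-oxo-4-(prop-1-en-2-yl)cyclohexyl]pentyl acetate
Product: 15 (1S,4S)-4-hydroxy-4-[(2R,5S)-5-(hydroxymethyl)-5-methyloxolan-2-yl]-1-[(2S,5S)-2-methyl-7-oxo-5-(prop-1-en-2-yl)oxepan-2-yl]pentyl acetate
Conditions: Me3SiOOSiMe3, TMSOTf (10 mol%), CH2Cl2, −40 → −20 °C; then citric acid, MeOH
Reagents that add atoms: bis(trimethylsilyl) peroxide C[Si](C)(C)OO[Si](C)(C)C
Why: Baeyer–Villiger oxidation with a silyl peroxide spares the isopropenyl group, and the quaternary C12 migrates in preference to the CH2 with retention, so the C12–O bond forms without loss of configuration.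

**Step 7**
Reactants: 15 (1S,4S)-4-hydroxy-4-[(2R,5S)-5-(hydroxymethyl)-5-methyloxolan-2-yl]-1-[(2S,5S)-2-methyl-7-oxo-5-(prop-1-en-2-yl)oxepan-2-yl]pentyl acetate
Product: 16 (1S,4S)-4-[(2R,5S)-5-formyl-5-methyloxolan-2-yl]-4-hydroxy-1-[(2S,5S)-2-methyl-7-oxo-5-(prop-1-en-2-yl)oxepan-2-yl]pentyl acetate
Conditions: Dess–Martin periodinane, pyridine, CH2Cl2, 0 °C
Reagents that add atoms: none
Why: Dess–Martin oxidation of the only primary alcohol gives the non-enolisable α-alkoxy aldehyde (in equilibrium with a bridged lactol to the C8 hydroxyl) while the tertiary alcohol and esters are inert.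

**Step 8**
Reactants: 16 (1S,4S)-4-[(2R,5S)-5-formyl-5-methyloxolan-2-yl]-4-hydroxy-1-[(2S,5S)-2-methyl-7-oxo-5-(prop-1-en-2-yl)oxepan-2-yl]pentyl acetate
Product: 17 (3S,6S,7S,10S)-10-[(2R,5S)-5-formyl-5-methyloxolan-2-yl]-6,7,10-trihydroxy-6-methyl-3-(prop-1-en-2-yl)undecanoic acid
Conditions: LiOH, THF/H2O, 0 °C → rt; then aq. HCl to pH 4
Reagents that add atoms: lithium hydroxide [Li+].[OH-]
Why: Saponification of the strained ε-lactone (and of the C11 acetate) unmasks the carboxylic acid and the C12 tertiary alcohol, and no stereocentre can epimerise because the aldehyde has no α-hydrogen.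

**Step 9**
Reactants: 17 (3S,6S,7S,10S)-10-[(2R,5S)-5-formyl-5-methyloxolan-2-yl]-6,7,10-trihydroxy-6-methyl-3-(prop-1-en-2-yl)undecanoic acid
Product: 18 (1S,2R,4S,7S,8S,11S,12R)-1,7,11-trimethyl-4-(prop-1-en-2-yl)-15-oxabicyclo[10.2.1]pentadecane-2,7,8,11-tetrol
Conditions: [Ir(dF(CF3)ppy)2(dtbbpy)]PF6 (2 mol%), CrCl3·3THF (20 mol%), 2,4,6-collidine, DMF (1 mM), blue LEDs (450 nm), rt
Reagents that add atoms: none
Why: Proposed new method: the excited iridium photocatalyst oxidises the carboxylate, loss of CO2 gives the primary C2 radical, divalent chromium traps it as an alkylchromium (trivalent chromium) that adds intramolecularly to the C3 aldehyde in a Felkin–Anh arrangement (ring oxygen anti, attack past the C18 methyl) to set 3R and close the 14-membered ring, and the reduced photocatalyst returns trivalent to divalent chromium while the acid proton frees the alkoxide; the closest known chemistry is the stoichiometric chromium-mediated decarboxylative addition of redox-active esters to aldehydes, photoredox/chromium dual-catalytic aldehyde allylation and alkylation, and Nozaki–Hiyama–Kishi macrocyclisation, none yet shown as a redox-neutral macrocyclisation from a free acid.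

**Step 10**
Reactants: 18 (1S,2R,4S,7S,8S,11S,12R)-1,7,11-trimethyl-4-(prop-1-en-2-yl)-15-oxabicyclo[10.2.1]pentadecane-2,7,8,11-tetrol
Product: 19 (1S,2R,4S,7S,8S,11S,12R)-7,11-dihydroxy-1,7,11-trimethyl-4-(prop-1-en-2-yl)-15-oxabicyclo[10.2.1]pentadecane-2,8-diyl diacetate
Conditions: Ac2O, pyridine, DMAP (cat.), CH2Cl2, 0 °C → rt
Reagents that add atoms: acetic anhydride CC(=O)OC(C)=O
Why: DMAP-catalysed acylation esterifies the two secondary alcohols (O3 and O11) while the tertiary C8 and C12 hydroxyls stay free.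

**Step 11**
Reactants: 19 (1S,2R,4S,7S,8S,11S,12R)-7,11-dihydroxy-1,7,11-trimethyl-4-(prop-1-en-2-yl)-15-oxabicyclo[10.2.1]pentadecane-2,8-diyl diacetate
Product: 20 2-[(1S,2R,4S,7S,8S,11S,12R)-2,8-diacetoxy-7,11-dihydroxy-1,7,11-trimethyl-15-oxabicyclo[10.2.1]pentadecan-4-yl]prop-2-enal
Conditions: SeO2, pyridine, 1,4-dioxane, 70 °C
Reagents that add atoms: selenium dioxide O=[Se]=O
Why: Selenium dioxide allylic oxidation (ene reaction then [2,3]-shift) converts the isopropenyl methyl group into the α-substituted acrolein, the methyl being preferred over the allylic methine.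

**Step 12**
Reactants: 20 2-[(1S,2R,4S,7S,8S,11S,12R)-2,8-diacetoxy-7,11-dihydroxy-1,7,11-trimethyl-15-oxabicyclo[10.2.1]pentadecan-4-yl]prop-2-enal
Product: 21 2-[(1S,2R,4S,7S,8S,11S,12R)-2,8-diacetoxy-7,11-dihydroxy-1,7,11-trimethyl-15-oxabicyclo[10.2.1]pentadecan-4-yl]prop-2-enoic acid
Conditions: NaClO2, NaH2PO4, 2-methylbut-2-ene, t-BuOH/H2O, 0 °C → rt
Reagents that add atoms: sodium chlorite [Na+].[O-]Cl=O
Why: Pinnick oxidation converts the enal into the acrylic acid without touching the alkene, the acetates or the tertiary alcohols.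

**Step 13**
Reactants: 21 2-[(1S,2R,4S,7S,8S,11S,12R)-2,8-diacetoxy-7,11-dihydroxy-1,7,11-trimethyl-15-oxabicyclo[10.2.1]pentadecan-4-yl]prop-2-enoic acid
Product: 22 CNP0343714.5
Conditions: 2,4,6-Cl3C6H2COCl, Et3N, THF, rt; then DMAP, PhMe (2 mM), 80 °C
Reagents that add atoms: none
Why: Yamaguchi lactonisation, in which the acylpyridinium of the acrylic acid is captured by the nearby tertiary C12 hydroxyl to close the seven-membered α-methylene lactone (the C8 hydroxyl could only give an eleven-membered ring), with no stereocentre touched.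

**Compound list**
1 | 4-bromo-2-methylbut-1-ene | C=C(C)CCBr | starting material
2 | methacrolein (2-methylprop-2-enal) | C=C(C)C=O | starting material
3 | Grignard reagent: (3-methylbut-3-en-1-yl)magnesium bromide | C=C(C)CC[Mg]Br | intermediate
4 | rac-2,6-dimethylhepta-1,6-dien-3-ol | C=C(C)CCC(O)C(C)=C | intermediate
5 | ethyl vinyl ether | C=COCC | starting material
6 | allyl vinyl ether: rac-3-(ethenyloxy)-2,6-dimethylhepta-1,6-diene | C=C(C)CCC(OC=C)C(C)=C | intermediate
7 | (4E)-4,8-dimethylnona-4,8-dienal | C=C(C)CC/C=C(\C)CCC=O | intermediate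
8 | (S)-(+)-carvone, (5S)-2-methyl-5-(prop-1-en-2-yl)cyclohex-2-en-1-one | CC1=CC[C@H](C(C)=C)CC1=O | starting material
9 | lithium enolate: lithium (5S)-2-methyl-5-(prop-1-en-2-yl)cyclohex-1-en-1-olate | CC1=C(O[Li])C[C@@H](C(C)=C)CC1 | intermediate
10 | (2S,5S)-2-[(1S,4E)-1-hydroxy-4,8-dimethylnona-4,8-dien-1-yl]-2-methyl-5-(prop-1-en-2-yl)cyclohexan-1-one | O=C1C[C@@H](C(C)=C)CC[C@@]1(C)[C@@H](O)CC/C(C)=C/CCC(C)=C | intermediate
11 | epoxy alcohol: (2S,5S)-2-{(1S)-1-hydroxy-3-[(2R,3R)-2-methyl-3-(3-methylbut-3-en-1-yl)oxiran-2-yl]propyl}-2-methyl-5-(prop-1-en-2-yl)cyclohexan-1-one | O=C1C[C@@H](C(C)=C)CC[C@@]1(C)[C@@H](O)CC[C@@]2(C)O[C@@H]2CCC(C)=C | intermediate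
12 | (1S)-1-[(1S,4S)-1-methyl-2-oxo-4-(prop-1-en-2-yl)cyclohexyl]-3-[(2R,3R)-2-methyl-3-(3-methylbut-3-en-1-yl)oxiran-2-yl]propyl acetate | O=C1C[C@@H](C(C)=C)CC[C@@]1(C)[C@@H](OC(C)=O)CC[C@@]2(C)O[C@@H]2CCC(C)=C | intermediate
13 | diol: (1S,4S,5R)-4,5-dihydroxy-4,8-dimethyl-1-[(1S,4S)-1-methyl-2-oxo-4-(prop-1-en-2-yl)cyclohexyl]non-8-en-1-yl acetate | O=C1C[C@@H](C(C)=C)CC[C@@]1(C)[C@@H](OC(C)=O)CC[C@](C)(O)[C@H](O)CCC(C)=C | intermediate
14 | (1S,4S)-4-hydroxy-4-[(2R,5S)-5-(hydroxymethyl)-5-methyloxolan-2-yl]-1-[(1S,4S)-1-methyl-2-oxo-4-(prop-1-en-2-yl)cyclohexyl]pentyl acetate | O=C1C[C@@H](C(C)=C)CC[C@@]1(C)[C@@H](OC(C)=O)CC[C@](C)(O)[C@H]2CC[C@@](C)(CO)O2 | intermediate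
15 | (1S,4S)-4-hydroxy-4-[(2R,5S)-5-(hydroxymethyl)-5-methyloxolan-2-yl]-1-[(2S,5S)-2-methyl-7-oxo-5-(prop-1-en-2-yl)oxepan-2-yl]pentyl acetate | O=C1C[C@@H](C(C)=C)CC[C@@](C)([C@@H](OC(C)=O)CC[C@](C)(O)[C@H]2CC[C@@](C)(CO)O2)O1 | intermediate
16 | (1S,4S)-4-[(2R,5S)-5-formyl-5-methyloxolan-2-yl]-4-hydroxy-1-[(2S,5S)-2-methyl-7-oxo-5-(prop-1-en-2-yl)oxepan-2-yl]pentyl acetate (open form shown) | O=C1C[C@@H](C(C)=C)CC[C@@](C)([C@@H](OC(C)=O)CC[C@](C)(O)[C@H]2CC[C@@](C)(C=O)O2)O1 | intermediate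
17 | (3S,6S,7S,10S)-10-[(2R,5S)-5-formyl-5-methyloxolan-2-yl]-6,7,10-trihydroxy-6-methyl-3-(prop-1-en-2-yl)undecanoic acid | OC(=O)C[C@@H](C(C)=C)CC[C@](C)(O)[C@@H](O)CC[C@](C)(O)[C@H]1CC[C@@](C)(C=O)O1 | intermediate
18 | (1S,2R,4S,7S,8S,11S,12R)-1,7,11-trimethyl-4-(prop-1-en-2-yl)-15-oxabicyclo[10.2.1]pentadecane-2,7,8,11-tetrol | O[C@@H]1C[C@@H](C(C)=C)CC[C@](C)(O)[C@@H](O)CC[C@](C)(O)[C@H]2CC[C@]1(C)O2 | intermediate
19 | (1S,2R,4S,7S,8S,11S,12R)-7,11-dihydroxy-1,7,11-trimethyl-4-(prop-1-en-2-yl)-15-oxabicyclo[10.2.1]pentadecane-2,8-diyl diacetate | CC(=O)O[C@@H]1C[C@@H](C(C)=C)CC[C@](C)(O)[C@@H](OC(C)=O)CC[C@](C)(O)[C@H]2CC[C@]1(C)O2 | intermediate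
20 | 2-[(1S,2R,4S,7S,8S,11S,12R)-2,8-diacetoxy-7,11-dihydroxy-1,7,11-trimethyl-15-oxabicyclo[10.2.1]pentadecan-4-yl]prop-2-enal | CC(=O)O[C@@H]1C[C@@H](C(=C)C=O)CC[C@](C)(O)[C@@H](OC(C)=O)CC[C@](C)(O)[C@H]2CC[C@]1(C)O2 | intermediate
21 | 2-[(1S,2R,4S,7S,8S,11S,12R)-2,8-diacetoxy-7,11-dihydroxy-1,7,11-trimethyl-15-oxabicyclo[10.2.1]pentadecan-4-yl]prop-2-enoic acid | CC(=O)O[C@@H]1C[C@@H](C(=C)C(O)=O)CC[C@](C)(O)[C@@H](OC(C)=O)CC[C@](C)(O)[C@H]2CC[C@]1(C)O2 | intermediate
22 | CNP0343714.5: (1S,3R,4S,7R,8S,11S,12S)-3,11-diacetoxy-4,7-epoxy-8-hydroxycembr-15(16)-en-17,12-olide (labels as defined above) | C=C1C(=O)O[C@@]2(C)CC[C@H]1C[C@@H](OC(C)=O)[C@]1(C)CC[C@@H](O1)[C@@](C)(O)CC[C@@H]2OC(C)=O | target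

**Totals**
Total step count: 13. Longest linear sequence: 13 steps (steps 1–13 from 1; 8 enters at step 3, 11 steps from there).

**Three steps most likely to fail**

Step 9 (the proposed new macrocyclisation). Risks: slow oxidation of the primary carboxylate; protonation of the alkylchromium before ring closure; masking of the aldehyde as its lactol; modest Felkin–Anh preference at C3. Fallback with known chemistry, setting out from 17: esterify the acid with N-hydroxyphthalimide (DIC, cat. DMAP) to the redox-active ester 1,3-dioxoisoindolin-2-yl (3S,6S,7S,10S)-10-[(2R,5S)-5-formyl-5-methyloxolan-2-yl]-6,7,10-trihydroxy-6-methyl-3-(prop-1-en-2-yl)undecanoate F3. Add F3 slowly to CrCl2 (4 equiv) and TMSCl in THF/DMA at rt (final 2 mM) for the thermal, stoichiometric decarboxylative chromium addition to the aldehyde. Fluoride work-up returns the route at 18.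

Step 4 (directed epoxidation and capping). Risks: the free O11 may open the epoxide at C8 to a C8–O–C11 oxolane before it is acetylated; the directing effect may give a low diastereomer ratio. Fallback, setting out from 10: acetylate first (Ac2O, DMAP) to (1S,4E)-4,8-dimethyl-1-[(1S,4S)-1-methyl-2-oxo-4-(prop-1-en-2-yl)cyclohexyl]nona-4,8-dien-1-yl acetate F1. Epoxidise only the trisubstituted alkene with m-CPBA (NaHCO3, CH2Cl2, −20 °C). Separate 12 by chromatography from its diastereomer (1S)-1-[(1S,4S)-1-methyl-2-oxo-4-(prop-1-en-2-yl)cyclohexyl]-3-[(2S,3S)-2-methyl-3-(3-methylbut-3-en-1-yl)oxiran-2-yl]propyl acetate F2. This epoxidation is not directed, so about half the material is lost as F2. The route is rejoined at 12.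

Step 13 (lactonisation onto a tertiary alcohol). Risk: the hindered C12 hydroxyl may not capture the activated acrylic acid. Fallback, setting out from 19 and bypassing 20 and 21:
- Ozonolysis (O3, CH2Cl2/MeOH, −78 °C; Me2S) gives the methyl ketone (1S,2R,4S,7S,8S,11S,12R)-4-acetyl-7,11-dihydroxy-1,7,11-trimethyl-15-oxabicyclo[10.2.1]pentadecane-2,8-diyl diacetate F4.
- Kinetic enolisation and triflation (KN(SiMe3)2, PhNTf2, THF, −78 °C) give 1-[(1S,2R,4S,7S,8S,11S,12R)-2,8-diacetoxy-7,11-dihydroxy-1,7,11-trimethyl-15-oxabicyclo[10.2.1]pentadecan-4-yl]ethenyl trifluoromethanesulfonate F5.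
- Carbonylation with Pd(PPh3)4 (zerovalent palladium), CO (1 atm) and i-Pr2NEt in DMF at 60 °C closes the lactone by capture of the acylpalladium by the C12 hydroxyl, giving 22 directly.

**Further compounds**
F1 | step 4 | (1S,4E)-4,8-dimethyl-1-[(1S,4S)-1-methyl-2-oxo-4-(prop-1-en-2-yl)cyclohexyl]nona-4,8-dien-1-yl acetate | O=C1C[C@@H](C(C)=C)CC[C@@]1(C)[C@@H](OC(C)=O)CC/C(C)=C/CCC(C)=C
F2 | step 4 | (1S)-1-[(1S,4S)-1-methyl-2-oxo-4-(prop-1-en-2-yl)cyclohexyl]-3-[(2S,3S)-2-methyl-3-(3-methylbut-3-en-1-yl)oxiran-2-yl]propyl acetate | O=C1C[C@@H](C(C)=C)CC[C@@]1(C)[C@@H](OC(C)=O)CC[C@]2(C)O[C@H]2CCC(C)=C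
F3 | step 9 | 1,3-dioxoisoindolin-2-yl (3S,6S,7S,10S)-10-[(2R,5S)-5-formyl-5-methyloxolan-2-yl]-6,7,10-trihydroxy-6-methyl-3-(prop-1-en-2-yl)undecanoate | O=C(C[C@@H](C(C)=C)CC[C@](C)(O)[C@@H](O)CC[C@](C)(O)[C@H]1CC[C@@](C)(C=O)O1)ON1C(=O)c2ccccc2C1=O
F4 | step 13 | (1S,2R,4S,7S,8S,11S,12R)-4-acetyl-7,11-dihydroxy-1,7,11-trimethyl-15-oxabicyclo[10.2.1]pentadecane-2,8-diyl diacetate | CC(=O)O[C@@H]1C[C@@H](C(C)=O)CC[C@](C)(O)[C@@H](OC(C)=O)CC[C@](C)(O)[C@H]2CC[C@]1(C)O2
F5 | step 13 | 1-[(1S,2R,4S,7S,8S,11S,12R)-2,8-diacetoxy-7,11-dihydroxy-1,7,11-trimethyl-15-oxabicyclo[10.2.1]pentadecan-4-yl]ethenyl trifluoromethanesulfonate | CC(=O)O[C@@H]1C[C@@H](C(=C)OS(=O)(=O)C(F)(F)F)CC[C@](C)(O)[C@@H](OC(C)=O)CC[C@](C)(O)[C@H]2CC[C@]1(C)O2
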